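The trap in these runs is to let the target's rate grow in step with the catalyst charged.

| flask | starting material | second substrate | gas | free catalyst | remark | time |
|---|---|---|---|---|---|---|
| north-east | 0.13 M | 1 equiv | 70 mM (held) | 13 mol% | run made earlier |  |
| north-west | 0.13 M | 1 equiv | 70 mM (held) | 30 mol% | run made earlier |  |
| flask | 0.13 M | 1.00 equiv | 70 mM (held) | 20 mol% |  | 40 min |

| run | time / min | target / % | starting material / % |
|---|---|---|---|
| north-east | 4.00 | 0.6 | 92.1 |
| north-east | 8.00 | 1.9 | 91.5 |
| north-east | 20.0 | 6.3 | 88.6 |
| north-east | 50.0 | 20.5 | 74.6 |
| north-west | 4.00 | 1.4 | 82.1 |
| north-west | 8.00 | 3.3 | 82.7 |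
| north-west | 20.0 | 12.9 | 75.1 |
| north-west | 50.0 | 37.6 | 53.2 |

(each reading ± 0.5 percentage points)

- at the start none of coupling partner is dissolved
- steps thought possible: coupling partner + catalyst intermediate A -> free catalyst + target; starting material + free catalyst <-> catalyst intermediate A; coupling partner + catalyst intermediate B -> free catalyst + second product; gas <-> coupling partner; second substrate + free catalyst <-> catalyst intermediate B

- the target standing at 40 min, as a percentage of the starting material charged
- concentration of coupling partner in solution at 40 min, in percent of saturation

Dissolved coupling partner starts at none, so I set aside the readings at 4.00 min and 8.00 min; my reckoning does not use them. From 20.0 min to 50.0 min the target gains 0.00473 min⁻¹ of the charge in the north-east run and 0.00823 min⁻¹ in the north-west run.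

What must I know well? Error in the north-east reading at 50.0 min, whose scatter is 0.5 percentage points, reaches the answer scaled by 0.667. But taking the order in catalyst as one moves the answer by 2 points, so the order is the number to get right. The two late rates put it at 0.662, below one, which I take as a sign that dissolved coupling partner stays under saturation, though I give that no figure.

Scaling the north-east rate by the catalyst ratio to that order gives 0.00630 min⁻¹ for the flask: this is the late rate, the target gained per minute as a share of the charge. Scaling the readings at 20.0 min likewise puts the flask at 9.11%, and the late rate carries it to 21.7% at 40 min.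

The forecast gives 22% (20% to 24%) and 73% of saturation (60% to 87%), taking the lower rate per intermediate at higher loading to suggest that “faster consumption holds the dissolved partner further below saturation”.

The flask gives 22.3% of target and 68.7% of saturation.

    coupling partner + catalyst intermediate A → free catalyst + target (k = 2.10 M⁻¹ min⁻¹)
    starting material + free catalyst ⇌ catalyst intermediate A (K = 20.0 M⁻¹, k = 28.0 M⁻¹ min⁻¹)
    coupling partner + catalyst intermediate B → free catalyst + second product (k = 0.330 M⁻¹ min⁻¹)
    gas ⇌ coupling partner, rate k4*(csat - [coupling partner]) (kL = 0.0580 min⁻¹)
    second substrate + free catalyst ⇌ catalyst intermediate B (K = 34.0 M⁻¹, k = 1.30 M⁻¹ min⁻¹)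

From 20.0 min to 40.0 min this flask gains 0.00651 min⁻¹ of the charge, against my late rate of 0.00630 min⁻¹. The neighbour is the same flask read at 1.5 h, past the last reading of either earlier run. My value at 20.0 min plus the late rate gives 53.2% there. That neighbour stands at 52.5%, with 43% of the starting material still unbound.

(The numbers in the tables were generated by integration with constants of no real substance; noise was put on by code.)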